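Atom numbering throughout is the germacrane/eudesmane one: ring carbons C1–C10, C11 the isopropyl CH (methyls C12, C13), C14 the methyl on C10, C15 the one-carbon substituent on C4.

## Analysis of the target

The target is a eudesmane, a trans-fused decalin. Ring A (C1–C5, C10) carries the exocyclic methylene C4=C15. Ring B (C5–C10) carries in a row the ring-fusion hydrogen at C5, the acyloxy group at C6 and the isopropyl group at C7, next to the methyl-bearing quaternary carbon C10. The four stereocentres are (5S,6S,7S,10R): the C14 methyl is axial on the β face, H5 is axial on the α face, the C6 oxygen is α and equatorial, and the isopropyl group is β and equatorial. H5, H6 and H7 are therefore all axial and mutually trans, so ring B holds its substituents in the thermodynamically preferred positions; only C10 cannot be corrected by equilibration. The sensitive groups are the 1,1-disubstituted alkene (it moves into the ring under acid and into conjugation whenever C6 is a ketone), the (E)-cinnamate with its free phenol, and the ester on a hindered carbinol flanked by the ring fusion and the isopropyl-bearing carbon. The difficulties are the quaternary C10 next to the C5–C6–C7 triad, an absolute configuration with no polar handle near C10, and keeping C4=C15 exocyclic. The strategy rests on the C5–C10 bond, which is common to both rings. Cutting it leaves the ten-membered ring C1–C10 with E alkenes at C1=C10 and C4=C5. If C6 is a ketone, the enone C4=C5–C6=O can enolise through C15, so that C5 becomes the nucleophilic α-carbon of a dienol and C4=C15 is left behind once C5 has bonded to C10. All fifteen skeletal carbons then map onto farnesol, and the acyl part is p-coumaric acid.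

## Retrosynthetic reasoning

**Phenol and ester.** The target 19 is taken back to its aryl silyl ether 18, and 18 is cut at the acyl–O6 bond into the alcohol 13 and the acid chloride 17. This is the only heteroatom link between the terpene and the arene, so the cut is convergent and puts the acid-, base- and light-sensitive cinnamate in last. The phenol must be masked or 17 would acylate itself. 17 comes from p-coumaric acid 14 through the silylated acid 16 (the bis-silyl compound 15 is only a transient). The forward acylation must work on a hindered equatorial alcohol without touching C4=C15.

**C6 carbinol.** 13 is taken back to the ketone 12 by removing the C6–H bond. The ketone is not an extra oxidation state, since the key step needs it. The forward reduction must give the equatorial alcohol. A hydride reagent would approach C6 from the α face, away from the axial C14 methyl, and give the axial epimer, so an electron-transfer reduction under product-stability control is planned. It must also be fast and mild enough not to move C4=C15 into conjugation.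

**C5–C10 (the strategic cut).** Cutting this one bond in 12 opens both six-membered rings and gives the ten-membered dienone 10. In the forward direction an acid protonates C1 of the C1=C10 alkene while C5, made nucleophilic through the C15 dienol 11, bonds to C10. This is preferred over any cut inside ring A or ring B because it removes the quaternary centre, the ring fusion and the exocyclic alkene from the problem at once. The trans fusion follows from the E geometry of the ring alkenes and a chair–chair transition state, and the alkene ends at C4=C15 because that is where the dienol leaves it. The step must select one enantiomeric conformer of a planar-chiral macrocycle, which is what the chiral acid is asked to do. C7 in 10 is α to the ketone and can equilibrate, so 10 may be used as the racemate.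

**Oxidation level at C6 and C11.** 10 comes from the allylic alcohol 9 by oxidation, and 9 from the trienol 8 by saturating only the isopropenyl alkene. The isopropenyl group is accepted in 8 because the ring closure delivers it for free. It must be reduced before any acid is applied, since a 1,1-disubstituted alkene would be protonated first.

**C6–C7 (ring closure).** 8 is cut between the carbinol carbon C6 and C7 to give the open-chain bromo-aldehyde 6. In the forward direction the allylchromium 7 formed from the allylic bromide adds through its γ-carbon to the aldehyde. This closure is chosen because it forms the ring at the only sp3–sp3 bond that carries a functional group, and because both E alkenes are already present in the chain and are not touched.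

**Chain functionalisation.** 6 is farnesol 1 with its two ends adjusted. The aldehyde comes from the alcohol 5, and 5 from the acetate 4 by removal of the ester. The bromide 4 comes from the alcohol 3, which comes from farnesyl acetate 2 by allylic oxidation of the terminal E-methyl group. No C–C bond other than the ring closure has to be made on the way to 10.

## Alternatives that were turned down

**Alternative 1:** Ring B is cut at C9–C10 and C5–C6, which leads back to the cyclohexenone keto ester A2 as dienophile and the 1-silyloxy-2-isopropylbutadiene A3. In the forward direction a chiral copper(II) bis(oxazoline) Lewis acid would chelate the two carbonyl groups of A2. The diene would add with its unsubstituted terminus to C10 and its oxygenated terminus to C5, giving the cis-fused adduct A1.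
- For it: two-point binding of a β-keto ester is a well-understood basis for enantiocontrol, the assembly is convergent, and C10 and the C6 oxygen come out of one intermolecular step with the right configuration. On the certainty of absolute stereocontrol this plan is stronger than the chosen one.
- Against it: both reacting carbons of the dienophile are fully substituted, so two adjacent quaternary carbons must form in the cycloaddition. The C5 ester has to be removed by deallylative decarboxylation. C5–H is then set by protonation next to the C4 ketone, where an angular methyl group leaves little trans preference, and the C6 silyloxy group sits β to that ketone, ready for elimination. C7 is still trigonal and needs a face-selective hydrogenation, and the hindered C4 carbonyl must be turned into the methylene.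
- Comparison: only two of the four stereocentres are final in A1 and five or more operations follow. The chosen route delivers the trans fusion, the equatorial isopropyl group and C4=C15 in the key step and needs three further steps.

**Alternative 2:** Both rings are cut at once, at C5–C10 and C1–C2, to the open-chain triene A5. In A5 a 2-(trimethylsilylmethyl)diene (C2=C3–C4=C5) is tethered through C6–C9 to the 1,1-disubstituted alkene C1=C10. Heating would bring about an intramolecular Diels–Alder reaction to the bicyclic allylsilane A4, and protodesilylation would then shift the ring alkene to C4=C15.
- For it: one thermal step builds both rings and C10. The silicon fixes the position of the exocyclic alkene, which is stronger than the kinetic control the chosen route relies on. C6 and C7 would be set beforehand in an open chain by dependable aldol- or crotylation-type chemistry, so no untested asymmetric catalysis is needed.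
- Against it: neither the diene nor the dienophile is activated and the dienophile must form a quaternary carbon, so a very high temperature has to be expected. Nothing in A5 separates the trans from the cis transition state beyond the preference of the C6 and C7 substituents for equatorial positions on the forming ring. The triene, with two stereocentres, an E-trisubstituted diene and the allylsilane, would cost about as many steps as the whole chosen route.
- Comparison: the chosen strategy takes the trans fusion from the geometry of a ring alkene and a chair–chair array, not from a weak conformational bias, and reaches its precursor from a C15 feedstock with a single C–C bond formation.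

**Alternative 3:** The decalin and the C6–O bond are taken back in one stroke to farnesyl diphosphate A7, to be converted by a sesquiterpene synthase into the alcohol A6, which is identical with 13. In the active site, ionisation of the diphosphate would be followed by closure of the ten-membered ring at C6–C7, a hydride shift that makes C11 the isopropyl carbon, transannular C5–C10 closure and capture of water at C6.
- For it: this is the same cascade logic as the chosen route, run by a catalyst that controls all four stereocentres at once. It would shorten the synthesis to three steps and is clearly superior in step economy and, if such an enzyme exists, in stereocontrol.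
- Against it: the plan depends on one specific protein whose product has exactly this hydroxylation site, alkene position and absolute configuration. Cationic cascades of this kind branch easily (proton loss instead of water capture, capture at another carbon, other hydride shifts), so the enzyme would first have to be found or engineered. A7 is a costly stoichiometric substrate outside a fermentation setting, and the step cannot be written as defined reagents acting on catalogue chemicals.
- Comparison: the chosen strategy keeps the biomimetic bond construction but replaces the protein by a small-molecule acid and the water capture by a ketone already at C6. It is longer, but every compound is defined, either enantiomer is open through the choice of catalyst, and the fallback does not depend on biology.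

Key step: step 9

Assumption (remark on the chemistry): 8, 9 and 10 are racemates and their SMILES show the enantiomer that maps onto the target. The enantiomer of the acid catalyst in step 9 that leads to (5S,10R) is taken to be identified in a first screen.

## Route

Step 1
Reactants: 1 (2E,6E)-farnesol
Product: 2 (2E,6E)-farnesyl acetate
Conditions: Ac2O, pyridine, DMAP (cat.), CH2Cl2, 0 °C to rt
Reagents that add atoms: acetic anhydride, CC(=O)OC(C)=O
Why: DMAP-catalysed acylation of a primary allylic alcohol; the acetate masks C6–OH (farnesol C1) and deactivates the neighbouring alkene toward the selenium ene reaction of step 2.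

Step 2
Reactants: 2 (2E,6E)-farnesyl acetate
Product: 3 (2E,6E,10E)-12-hydroxy-3,7,11-trimethyldodeca-2,6,10-trien-1-yl acetate
Conditions: SeO2 (cat.), t-BuOOH, salicylic acid (cat.), CH2Cl2, 0 °C to rt, stopped before full conversion
Reagents that add atoms: selenium dioxide (catalytic oxygen carrier), O=[Se]=O; tert-butyl hydroperoxide (terminal oxidant), CC(C)(C)OO
Why: Allylic oxidation by SeO2 (ene reaction, then [2,3]-sigmatropic shift) takes place at the most electron-rich, terminal trisubstituted alkene and on its E-methyl group, so the (10E)-allylic alcohol should be the main product; the catalytic variant limits over-oxidation to the enal.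

Step 3
Reactants: 3 (2E,6E,10E)-12-hydroxy-3,7,11-trimethyldodeca-2,6,10-trien-1-yl acetate
Product: 4 (2E,6E,10E)-12-bromo-3,7,11-trimethyldodeca-2,6,10-trien-1-yl acetate
Conditions: CBr4, PPh3, CH2Cl2, 0 °C
Reagents that add atoms: carbon tetrabromide, BrC(Br)(Br)Br
Why: Appel reaction; SN2 displacement of the alkoxyphosphonium group at the primary allylic carbon at low temperature should keep the (10E) geometry and avoid allylic transposition.

Step 4
Reactants: 4 (2E,6E,10E)-12-bromo-3,7,11-trimethyldodeca-2,6,10-trien-1-yl acetate
Product: 5 (2E,6E,10E)-12-bromo-3,7,11-trimethyldodeca-2,6,10-trien-1-ol
Conditions: DIBAL-H (2.2 equiv), CH2Cl2, −78 °C; aq. potassium sodium tartrate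
Reagents that add atoms: none
Why: Reductive cleavage of the acetate with an aluminium hydride at −78 °C; this is chosen over basic methanolysis because an alkoxide would substitute the allylic bromide, whereas DIBAL-H reduces the ester much faster than it attacks a primary allylic bromide at this temperature.

Step 5
Reactants: 5 (2E,6E,10E)-12-bromo-3,7,11-trimethyldodeca-2,6,10-trien-1-ol
Product: 6 (2E,6E,10E)-12-bromo-3,7,11-trimethyldodeca-2,6,10-trienal
Conditions: activated MnO2 (excess), CH2Cl2, rt
Reagents that add atoms: none
Why: MnO2 oxidation of a primary allylic alcohol to the enal; the neutral heterogeneous oxidant should leave the allylic bromide and the (2E) geometry untouched.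

Step 6
Reactants: 6 (2E,6E,10E)-12-bromo-3,7,11-trimethyldodeca-2,6,10-trienal
Product: 8 rac-(6R*,7S*)-germacra-1(10)E,4E,11-trien-6-ol [(1R*,2E,6E,10S*)-3,7-dimethyl-10-(prop-1-en-2-yl)cyclodeca-2,6-dien-1-ol; OH and isopropenyl trans], via allylchromium(III) dichloride 7 (not isolated)
Conditions: CrCl2 (excess), THF, rt, slow addition of 6 (final concentration about 3 mM)
Reagents that add atoms: none
Why: Intramolecular Nozaki–Hiyama allylation: Cr(II) inserts into the C–Br bond and the allylchromium 7 adds through its γ-carbon (C7) to the aldehyde carbon (C6) in a closed six-membered chair transition state, which closes the ten-membered ring and leaves C11=C12 as the isopropenyl group; high dilution favours ring closure over oligomerisation. C6 and C7 form as a racemic pair, expected mainly trans from the chair transition state, and the C6 configuration is erased again in step 8.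

Step 7
Reactants: 8 rac-(6R*,7S*)-germacra-1(10)E,4E,11-trien-6-ol
Product: 9 rac-(6S*,7S*)-germacra-1(10)E,4E-dien-6-ol [(1S*,2E,6E,10S*)-3,7-dimethyl-10-(propan-2-yl)cyclodeca-2,6-dien-1-ol; same relative arrangement as 8]
Conditions: H2 (1 atm), RhCl(PPh3)3 (5–10 mol%), toluene, rt
Reagents that add atoms: none
Why: Homogeneous hydrogenation with the rhodium(I) phosphine complex discriminates by steric access, so the 1,1-disubstituted isopropenyl alkene should be reduced well before the two trisubstituted ring alkenes; no stereocentre is created. Room temperature is kept because germacra-1(10),4-dienes undergo Cope rearrangement on heating.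

Step 8
Reactants: 9 rac-(6S*,7S*)-germacra-1(10)E,4E-dien-6-ol
Product: 10 rac-(E,E)-germacra-1(10),4-dien-6-one [(2E,6E)-3,7-dimethyl-10-(propan-2-yl)cyclodeca-2,6-dien-1-one; enantiomer drawn: 7S]
Conditions: activated MnO2 (excess), CH2Cl2, 0 °C to rt; filtration, chromatography on Et3N-deactivated silica, storage cold
Reagents that add atoms: none
Why: MnO2 oxidation of a secondary allylic alcohol to the conjugated enone under neutral conditions; C6 becomes the ketone and C7 its epimerisable α-carbon. Neutral, cold handling should prevent premature transannular reaction, E/Z isomerisation of the enone and Cope rearrangement.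

Step 9
Reactants: 10 rac-(E,E)-germacra-1(10),4-dien-6-one
Product: 12 (5S,7S,10R)-eudesm-4(15)-en-6-one [(2S,4aR,8aS)-4a-methyl-8-methylidene-2-(propan-2-yl)octahydronaphthalen-1(2H)-one], via C15 dienol 11 (not isolated)
Conditions: confined chiral imidodiphosphorimidate Brønsted acid (5 mol%), CHCl3, −40 to −20 °C
Reagents that add atoms: none
Why: Proposed new method: the acid binds the C6 carbonyl and its conjugate base removes a proton from C15 (the methyl group cis to C6 on the E-enone), which gives the dienol 11 in low concentration; the acid then protonates C1 of the C1=C10 alkene on its outer face while C5 of the dienol, held within bonding distance of C10 in the crossed chair–chair conformer, attacks the developing tertiary cation, and loss of the O–H proton returns the C6 ketone with C4=C15 left exocyclic (direct attack of the enone C4=C5 bond through C5 followed by proton loss from C15 would converge on the same product). The closest known reaction types are the acid-mediated transannular cyclisation of germacradienones to eudesmenones without catalyst control, and enantioselective cation–olefin cyclisations and alkene hydrofunctionalisations with confined chiral acids. Ring A (C1–C5, C10) closes 6-endo with respect to the protonated alkene and enol-exo with respect to the nucleophile, ring B (C5–C10) closes 6-exo with respect to that alkene and enol-endo, and the single new bond C5–C10 closes both. The relative configuration of C5 and C10 follows from the macrocycle: in the reacting conformer the C14 methyl and C5–H point to opposite faces of the ring, and the E geometry of the 1(10)-alkene and of the C4=C5 bond from which the dienol derives keeps them there, so the new bond gives the trans-decalin. The absolute configuration of C5 and C10 is set by the catalyst pocket, which has to select one of the two enantiomeric chair–chair conformers of the planar-chiral ring. C7 is controlled by matching and equilibration: in the selected conformer only the (7S) enantiomer of 10 carries the isopropyl group pseudo-equatorially and reacts fast, the (7R) enantiomer is fed into it by acid-catalysed enolisation toward C7 (dynamic kinetic resolution), and the equatorial position is also the stable one next to the ketone in 12. The step needs enantioface selection, enolisation toward C15 and not C3 (secured by the cis relation of C15 to the carbonyl and the internal proton relay of the bound acid), and survival of the β,γ-unsaturated ketone, for which low temperature and a catalytic, non-nucleophilic acid are chosen.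

Step 10
Reactants: 12 (5S,7S,10R)-eudesm-4(15)-en-6-one
Product: 13 (5S,6S,7S,10R)-eudesm-4(15)-en-6-ol [6α-ol; (1S,2S,4aR,8aS)-4a-methyl-8-methylidene-2-(propan-2-yl)decahydronaphthalen-1-ol]
Conditions: SmI2 (2.5 equiv), H2O, Et3N, THF, 0 °C, minutes
Reagents that add atoms: none
Why: Electron-transfer reduction with SmI2–water–amine goes through a ketyl and an organosamarium that is protonated to the more stable alcohol, here the equatorial 6α-alcohol with C6–H axial and anti to H5 and H7; a hydride reagent would instead approach from the α face, away from the axial C14 methyl, and give the axial epimer. The reduction should be complete within minutes at 0 °C, which leaves little time for base-induced migration of C4=C15 into conjugation.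

Step 11
Reactants: 14 p-coumaric acid [(E)-3-(4-hydroxyphenyl)prop-2-enoic acid]
Product: 16 (E)-3-[4-(tert-butyldimethylsilyloxy)phenyl]prop-2-enoic acid, via bis-silyl derivative 15 (not isolated)
Conditions: TBSCl (2.2 equiv), imidazole, DMF, rt; then AcOH/THF/H2O, rt
Reagents that add atoms: tert-butyldimethylsilyl chloride, CC(C)(C)[Si](C)(C)Cl
Why: Silyl protection of both acidic OH groups followed by selective hydrolysis of the far more labile silyl ester 15 in aqueous acetic acid; the aryl silyl ether should survive these conditions.

Step 12
Reactants: 16 (E)-3-[4-(tert-butyldimethylsilyloxy)phenyl]prop-2-enoic acid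
Product: 17 (E)-3-[4-(tert-butyldimethylsilyloxy)phenyl]prop-2-enoyl chloride
Conditions: (COCl)2, DMF (cat.), CH2Cl2, 0 °C to rt; evaporation, used crude
Reagents that add atoms: oxalyl chloride, O=C(Cl)C(=O)Cl
Why: Acid chloride formation through the Vilsmeier-type chloroiminium species; the aryl silyl ether should tolerate the short exposure to HCl in CH2Cl2 and the E alkene is not affected.

Step 13
Reactants: 13 (5S,6S,7S,10R)-eudesm-4(15)-en-6-ol; 17 (E)-3-[4-(tert-butyldimethylsilyloxy)phenyl]prop-2-enoyl chloride
Product: 18 (5S,6S,7S,10R)-eudesm-4(15)-en-6-yl (E)-3-[4-(tert-butyldimethylsilyloxy)phenyl]prop-2-enoate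
Conditions: Et3N, DMAP, CH2Cl2, 0 °C to rt
Reagents that add atoms: none
Why: DMAP-catalysed acylation of the hindered secondary alcohol through the N-acylpyridinium ion; the C6–O bond is not broken, so the configuration at C6 is retained, and the conditions are not acidic enough to move C4=C15.

Step 14
Reactants: 18 (5S,6S,7S,10R)-eudesm-4(15)-en-6-yl (E)-3-[4-(tert-butyldimethylsilyloxy)phenyl]prop-2-enoate
Product: 19 (5S,6S,7S,10R)-eudesm-4(15)-en-6-yl (E)-3-(4-hydroxyphenyl)prop-2-enoate [CNP0321375.1; (1S,2S,4aR,8aS)-4a-methyl-8-methylidene-2-(propan-2-yl)decahydronaphthalen-1-yl (2E)-3-(4-hydroxyphenyl)prop-2-enoate]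
Conditions: TBAF (1.1 equiv), AcOH (1.1 equiv), THF, 0 °C
Reagents that add atoms: none
Why: Fluoride-mediated cleavage of the aryl silyl ether; the acetic acid buffer protonates the phenoxide as it forms and should protect the cinnamate ester from transesterification or hydrolysis.

## Compound list

1 | (2E,6E)-farnesol | CC(C)=CCC/C(C)=C/CC/C(C)=C/CO | starting material
2 | (2E,6E)-farnesyl acetate | CC(C)=CCC/C(C)=C/CC/C(C)=C/COC(C)=O | intermediate
3 | (2E,6E,10E)-12-hydroxy-3,7,11-trimethyldodeca-2,6,10-trien-1-yl acetate | OC/C(C)=C/CC/C(C)=C/CC/C(C)=C/COC(C)=O | intermediate
4 | (2E,6E,10E)-12-bromo-3,7,11-trimethyldodeca-2,6,10-trien-1-yl acetate | BrC/C(C)=C/CC/C(C)=C/CC/C(C)=C/COC(C)=O | intermediate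
5 | (2E,6E,10E)-12-bromo-3,7,11-trimethyldodeca-2,6,10-trien-1-ol | BrC/C(C)=C/CC/C(C)=C/CC/C(C)=C/CO | intermediate
6 | (2E,6E,10E)-12-bromo-3,7,11-trimethyldodeca-2,6,10-trienal | BrC/C(C)=C/CC/C(C)=C/CC/C(C)=C/C=O | intermediate
7 | allylchromium(III) dichloride derived from 6 (Cr on C12; drawn η1, THF ligands omitted) | Cl[Cr](Cl)C/C(C)=C/CC/C(C)=C/CC/C(C)=C/C=O | intermediate (not isolated)
8 | rac-(6R*,7S*)-germacra-1(10)E,4E,11-trien-6-ol (racemate, one enantiomer drawn) | CC(=C)[C@@H]1CC/C(C)=C/CC/C(C)=C/[C@H]1O | intermediate
9 | rac-(6S*,7S*)-germacra-1(10)E,4E-dien-6-ol (racemate, one enantiomer drawn) | CC(C)[C@@H]1CC/C(C)=C/CC/C(C)=C/[C@H]1O | intermediate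
10 | rac-(E,E)-germacra-1(10),4-dien-6-one (racemate, 7S enantiomer drawn) | CC(C)[C@@H]1CC/C(C)=C/CC/C(C)=C/C1=O | intermediate
11 | (7S)-germacra-1(10)E,4(15),5-trien-6-ol (C15 dienol, OH cis to C4) | CC(C)[C@@H]1CC/C(C)=C/CCC(=C)/C=C1\O | intermediate (not isolated)
12 | (5S,7S,10R)-eudesm-4(15)-en-6-one | C=C1CCC[C@]2(C)CC[C@@H](C(C)C)C(=O)[C@@H]12 | intermediate
13 | (5S,6S,7S,10R)-eudesm-4(15)-en-6-ol | C=C1CCC[C@]2(C)CC[C@@H](C(C)C)[C@H](O)[C@@H]12 | intermediate
14 | p-coumaric acid | O=C(O)/C=C/c1ccc(O)cc1 | starting material
15 | tert-butyldimethylsilyl (E)-3-[4-(tert-butyldimethylsilyloxy)phenyl]prop-2-enoate | CC(C)(C)[Si](C)(C)OC(=O)/C=C/c1ccc(O[Si](C)(C)C(C)(C)C)cc1 | intermediate (not isolated)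
16 | (E)-3-[4-(tert-butyldimethylsilyloxy)phenyl]prop-2-enoic acid | O=C(O)/C=C/c1ccc(O[Si](C)(C)C(C)(C)C)cc1 | intermediate
17 | (E)-3-[4-(tert-butyldimethylsilyloxy)phenyl]prop-2-enoyl chloride | O=C(Cl)/C=C/c1ccc(O[Si](C)(C)C(C)(C)C)cc1 | intermediate
18 | (5S,6S,7S,10R)-eudesm-4(15)-en-6-yl (E)-3-[4-(tert-butyldimethylsilyloxy)phenyl]prop-2-enoate | C=C1CCC[C@]2(C)CC[C@@H](C(C)C)[C@H](OC(=O)/C=C/c3ccc(O[Si](C)(C)C(C)(C)C)cc3)[C@@H]12 | intermediate
19 | (5S,6S,7S,10R)-eudesm-4(15)-en-6-yl (E)-3-(4-hydroxyphenyl)prop-2-enoate | C=C1CCC[C@]2(C)CC[C@@H](C(C)C)[C@H](OC(=O)/C=C/c3ccc(O)cc3)[C@@H]12 | target

## Step count and least certain steps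

Total: 14 steps. Longest linear sequence: 12 steps (steps 1–10, 13, 14); the acyl side chain takes 2 steps (11, 12).

**Step 9 (key step).** Several processes could defeat it:
- The catalyst may not discriminate well enough between the two enantiomeric chair–chair conformers of the flexible ring.
- Enolisation toward C7 may be slower than cyclisation, so that only the matched half of the racemate is funnelled.
- The acid may move C4=C15 of the product into conjugation with the C6 ketone after ring closure.
- The C10 cation may be quenched by proton loss or by the carbonyl oxygen instead of by C5.

The fallback uses known chemistry, sets out from 10 and comes back at 13. Racemic 10 would be cyclised with a catalytic achiral sulfonic acid (p-TsOH, CH2Cl2, −20 °C), the known acid-mediated transannular closure of germacradienones. Each enantiomer of 10 should react through the chair–chair conformer with the isopropyl group equatorial, so 12 would form together with its enantiomer, ent-eudesm-4(15)-en-6-one F1. Reduction as in step 10 would give 13 together with ent-eudesm-4(15)-en-6-ol F2. Esterification of this racemate with (1S)-camphanic chloride (pyridine, DMAP) would give two diastereomers, the camphanate of 13 F3 and the camphanate of the enantiomeric alcohol F4, to be separated by chromatography or crystallisation. Saponification of F3 (KOH, MeOH/H2O) would return 13 as a single enantiomer. The price is three extra steps and half of the material.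

**Step 6.** Intermolecular coupling to dimers and oligomers, or protonation of the allylchromium before it finds the aldehyde, could outrun the closure of the strained ten-membered ring. The fallback sets out from 6 and comes back at 8. The nucleophile would be generated catalytically by umpolung: Pd(PPh3)4 (cat.) and Et2Zn in THF under slow addition, where oxidative addition gives a π-allylpalladium complex that transmetalates to an allylzinc species. This closes the same C6–C7 bond through the same kind of chair transition state in a homogeneous solution, where the low stationary concentration is easier to keep than over a suspended chromium salt.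

**Step 7.** The strained E alkenes of the ring may be reduced along with the isopropenyl group, or a rhodium hydride may isomerise the isopropenyl group to the isopropylidene. The fallback sets out from 8 and comes back at 9, and replaces hydrogenation by hydroboration and deoxygenation. 9-BBN (excess, THF, 0 °C to rt; then NaOH, H2O2) adds only to the 1,1-disubstituted alkene and should give the 6,12-diol F5 (C11 epimers, both usable). Selective sulfonylation of the primary alcohol (TsCl, pyridine, 0 °C) would give the 12-tosylate F6, and LiBHEt3 (THF, 0 °C) would replace the tosylate by hydrogen to give 9.

**Step 10.** Protonation of the samarium intermediate may not be selective enough for the equatorial alcohol, or the amine may shift C4=C15 into conjugation before the ketone is reduced. The fallback sets out from 12 and comes back at 13. A dissolving-metal reduction (Li, liquid NH3/THF, t-BuOH, −78 °C, NH4Cl quench) moves the stereo-determining event to an alkali-metal carbanion that settles into the equatorial alkoxide before protonation. This is the classical way to the more stable alcohol from a ketone whose axial face is blocked by an angular methyl group, and the isolated alkene is not reduced under these conditions.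

## Further compounds

F1 | step 9 | (5R,7R,10S)-eudesm-4(15)-en-6-one (enantiomer of 12) | C=C1CCC[C@@]2(C)CC[C@H](C(C)C)C(=O)[C@H]12
F2 | step 9 | (5R,6R,7R,10S)-eudesm-4(15)-en-6-ol (enantiomer of 13) | C=C1CCC[C@@]2(C)CC[C@H](C(C)C)[C@@H](O)[C@H]12
F3 | step 9 | (5S,6S,7S,10R)-eudesm-4(15)-en-6-yl (1S,4R)-camphanate | C=C1CCC[C@]2(C)CC[C@@H](C(C)C)[C@H](OC(=O)[C@@]34CC[C@@](C)(C(=O)O3)C4(C)C)[C@@H]12
F4 | step 9 | (5R,6R,7R,10S)-eudesm-4(15)-en-6-yl (1S,4R)-camphanate | C=C1CCC[C@@]2(C)CC[C@H](C(C)C)[C@@H](OC(=O)[C@@]34CC[C@@](C)(C(=O)O3)C4(C)C)[C@H]12
F0 | step 6 | none | none
F5 | step 7 | rac-(6S*,7S*)-germacra-1(10)E,4E-diene-6,12-diol (C11 epimers; one enantiomer drawn) | CC(CO)[C@@H]1CC/C(C)=C/CC/C(C)=C/[C@H]1O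
F6 | step 7 | rac-(6S*,7S*)-6-hydroxygermacra-1(10)E,4E-dien-12-yl 4-methylbenzenesulfonate (C11 epimers; one enantiomer drawn) | Cc1ccc(S(=O)(=O)OCC(C)[C@@H]2CC/C(C)=C/CC/C(C)=C/[C@H]2O)cc1
F0 | step 10 | none | none
A1 | alternative 1 | cis-fused allyl keto ester Diels–Alder adduct (allyl (1S,4aR,8aS)-type 1-(tert-butyldimethylsilyloxy)-4a-methyl-8-oxo-2-(propan-2-yl)-octahydronaphthalene-8a-carboxylate, C7=C8 alkene) | O=C1CCC[C@]2(C)CC=C(C(C)C)[C@H](O[Si](C)(C)C(C)(C)C)[C@]12C(=O)OCC=C
A2 | alternative 1 | allyl 2-methyl-6-oxocyclohex-1-ene-1-carboxylate | CC1=C(C(=O)OCC=C)C(=O)CCC1
A3 | alternative 1 | tert-butyldimethyl{[(1E)-2-(propan-2-yl)buta-1,3-dien-1-yl]oxy}silane | C=C/C(C(C)C)=C/O[Si](C)(C)C(C)(C)C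
A4 | alternative 2 | trans-fused bicyclic allylsilane (6α-silyloxy-15-trimethylsilyl-eudesm-3-ene) | C[Si](C)(C)CC1=CCC[C@]2(C)CC[C@@H](C(C)C)[C@H](O[Si](C)(C)C(C)(C)C)[C@@H]12
A5 | alternative 2 | open-chain triene (E-diene C2=C3–C4(CH2SiMe3)=C5, C6 silyloxy, C7 isopropyl, C1=C10 isopropenyl end) | C=C/C(C[Si](C)(C)C)=C/[C@@H](O[Si](C)(C)C(C)(C)C)[C@H](C(C)C)CCC(C)=C
A6 | alternative 3 | (5S,6S,7S,10R)-eudesm-4(15)-en-6-ol (identical with 13) | C=C1CCC[C@]2(C)CC[C@@H](C(C)C)[C@H](O)[C@@H]12
A7 | alternative 3 | (2E,6E)-farnesyl diphosphate | CC(C)=CCC/C(C)=C/CC/C(C)=C/COP(=O)(O)OP(=O)(O)O
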